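## The problem

Marchantin G (18) is an 18-membered cyclophane of four benzene rings. Ring A (para-linked) and ring B are joined by a diaryl ether oxygen, ring C (meta-linked) and ring D by a second one, ring D and ring A by a CH2–CH2 bridge, and ring B and ring C by a C(=O)–CH2 bridge whose carbonyl carbon sits on ring B. There is no stereogenic centre and no hindered axis, so nothing has to be controlled or relayed stereochemically; the task is regiochemistry, two differently hindered aryl–oxygen bonds, and the closure of a large ring. Ring D carries the hydroxyl group (C1), the ring C aryloxy group (C2) and the ethylene bridge (C3) on three adjacent carbons, so the ether oxygen at C2 is flanked on both sides, and arylating a 2,6-disubstituted phenol to make this bond is the classical weak point. Ring B is a 3,4,5-trioxygenated aryl ketone with the acyl group para to the central oxygen, a position that electrophilic acylation of a 1,2,3-trioxygenated benzene does not reach, so the ketone carbon has to arrive with ring B. The free catechol of ring B is air-sensitive and the CH2 between the ketone and ring C is acidic and prone to aldol and oxidative side reactions under base; the three phenols should therefore stay masked to the end and the keto bridge should be completed late. The feature that opens a way in is ring D itself: C4, C5 and C6 are unsubstituted CH carbons, and C6–C1(O)–C2(O)–C3(C) corresponds to a 1-alkyl-2-aryloxy-3-siloxybuta-1,3-diene, so the C3–C4 and C5–C6 bonds can be made by cycloaddition with a two-carbon alkyne unit after the crowded ether oxygen is already in place.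

## Retrosynthesis

**Deprotection.** The three O–CH3 bonds of tri-O-methyl ether 17 are cut last. Methyl ethers are preferred to benzyl or silyl groups because they pass unchanged through fluoride, strong base, palladium and copper. One Lewis-acid step must then free all three phenols of 18 without touching the diaryl ethers or the ketone.

**Ring opening.** The macrocycle of 17 is opened at the CH2–ring C bond of the keto bridge, giving the open-chain bromo ketone 16. The neighbouring cuts are less attractive. Opening at the ring A–O–ring B ether would require a copper-mediated ring closure at a bromide flanked by a methoxy group, in the presence of an acidic 1,2-diarylethanone. Opening at the ring C–O–ring D ether would put the most hindered bond of the molecule into the ring-closing step. The chosen cut leaves only an aryl bromide and an aryl methyl ketone, which need no protection earlier. The forward reaction, an intramolecular palladium-catalysed enolate arylation, must outrun intermolecular coupling; the ring is large and unstrained, so high dilution is the main requirement.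

**Ring D oxygen.** 16 is the methyl ether of phenol 15. The methyl group keeps the ring D oxygen from consuming base or binding palladium in the ring closure and leaves with the other two.

**Ring D (key disconnection).** In 15, ring D is taken apart at C3–C4 and C5–C6, giving the Z-configured 2-siloxy-3-aryloxydiene 11 and ethynyl p-tolyl sulfone 12. Compared with arylating the oxygen of a 2,6-disubstituted phenol by ring C, this cut removes the hindered coupling altogether, because the ring C–O bond is already present in 11. The precursor is acyclic and comes from three simple pieces. The forward step needs a [4+2] cycloaddition with the chain outside the s-cis diene (hence Z) and a clean loss of sulfinate; regiochemistry does not matter. Two spectator choices are deliberate. The ring A oxygen already carries ring B, so no protecting group is needed there and the route is convergent. The ring B acetyl group travels as its enol silane, formed and cleaved together with the diene oxygen.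

**Diene.** Diene 11 is the double enol silane of diketone 10. The C3=C4 double bond of 10 is cut by an olefination into ketophosphonate 9 and aldehyde 6. The olefination should fix the geometry under thermodynamic control (acyl trans to alkyl), and the enolisation must occur kinetically at the methyl group, not at the γ-CH2.

**Hindered ether.** Phosphonate 9 is cut at the O–C(sp3) bond into 3-bromophenol 7 and diazophosphonate 8. This is where the crowded ether of the target is really made: a rhodium carbenoid inserts into the O–H bond of a phenol with no ortho substituent. Bromine, not chlorine, is placed on ring C because the copper coupling is finished before ring C enters, so the more reactive halide can be reserved for the palladium step.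

**Ring A–ring B fragment.** Aldehyde 6 comes from alcohol 5 by oxidation. 5 is cut at the ring A–O–ring B ether into bromo ketone 3 and 3-(4-hydroxyphenyl)propan-1-ol 4; an intermolecular Ullmann coupling on small molecules is far more forgiving than the same bond as a ring closure. 3 comes from acetovanillone 1 through bromophenol 2, the free hydroxyl of 1 directing bromine to the one position required.

## Roads not taken

**Alternative 1:** The cut is the ring C–O bond of the ring C–O–ring D ether, made as the ring closure. In the forward direction the ring D phenoxide of the open-chain fluoronitroarene A1 displaces fluoride ortho to a temporary nitro group and gives macrocycle A2.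
- Merits: nitro-activated SNAr etherification is among the most dependable ways to close diaryl ether cyclophanes, it tolerates a hindered phenoxide, and it forms the difficult bond and the ring in one step from two convergent halves.
- Weak points: the nitro group must be introduced and then removed on the macrocycle (reduction, diazotisation, reductive removal). The ketone must be carried as a ketal, because its CH2 is both α to the carbonyl and para-nitrobenzylic, and even the ketal is exposed to base-induced β-elimination from that position. The 1,2,3-substituted ring D still has to be sourced separately.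
- Comparison: in the reliability of the ring closure this road is better than the chosen one, whose palladium ring closure extends a small-ring reaction to a large ring. The chosen plan sets against it that it needs no activating group and no ketal, forms the hindered C–O bond on an unhindered phenol, and is shorter (eleven steps, longest line ten).

**Alternative 2:** The cut is the ring B–C(=O) bond. In the forward direction, irradiation of the 18-membered arylacetate macrolactone A3 moves the acyl group from the central ring B oxygen to the para carbon (photo-Fries shift) and gives keto-phenol A4.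
- Merits: macrolactonisation is the most reliable ring closure available, both ortho positions of the ester oxygen are blocked so only the para shift can occur, and the acyl group lands exactly where Friedel–Crafts chemistry cannot put it, with the ring size unchanged.
- Weak points: the arylacetyl radical of the intermediate radical pair loses CO quickly to a benzyl radical, so decarbonylated products and the free phenol compete. Para recombination inside a tethered macrocycle requires reorganisation of the radical pair. The aryl ketone product absorbs the light and limits conversion. The hindered ring C–O–ring D ether would still have to be made by a classical coupling.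
- Comparison: the ring closure itself is better than in the chosen plan. The chosen plan sets against it that its key step is a thermal cycloaddition of a known type placed mid-route, not a low-conversion photoreaction at the end, and that it solves the hindered ether.

**Alternative 3:** The cuts are the ring D–CH2 bond and the ring D C–O bond of the future ether oxygen. In the forward direction the aryne A5 takes up a 2-arylethyl carbon nucleophile at the carbon meta to methoxy, and the resulting aryl anion ortho to methoxy is oxygenated, giving phenol A6.
- Merits: the 1,2,3-pattern of ring D is reached in one operation from cheap materials, and the regiochemistry of addition to 3-alkoxyarynes is well understood.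
- Weak points: A6 is a 2,6-disubstituted phenol, so the hindered oxygen still has to be arylated by ring C, which is the hardest bond of the target. Three-component aryne couplings with primary alkyl nucleophiles and an oxygen electrophile are not efficient. Both the second ether and the ring closure remain to be solved.
- Comparison: for assembling ring D alone this road is quicker than the six steps that lead to 15. The chosen plan sets against it that in 15 the crowded ether already exists and ring B is already attached.

Key step: step 8

Assumption: cycloadduct 13 is drawn as the regioisomer expected from the larger frontier coefficient at the CH2 terminus of the siloxydiene (sulfonyl next to the alkyl-bearing carbon); the other regioisomer would give the same arene 14.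

## Route

Step 1
Reactants: 1 1-(4-hydroxy-3-methoxyphenyl)ethan-1-one (acetovanillone)
Product: 2 1-(3-bromo-4-hydroxy-5-methoxyphenyl)ethan-1-one
Conditions: Br2, NaOAc, AcOH, rt
Reagents that add atoms: bromine, BrBr
Why: Electrophilic aromatic bromination; the free hydroxyl directs to its only open ortho position, the para position being occupied by the acetyl group, and NaOAc buffers HBr so the ketone is not α-brominated.

Step 2
Reactants: 2 1-(3-bromo-4-hydroxy-5-methoxyphenyl)ethan-1-one
Product: 3 1-(3-bromo-4,5-dimethoxyphenyl)ethan-1-one
Conditions: MeI, K2CO3, acetone, reflux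
Reagents that add atoms: iodomethane, CI
Why: Williamson O-methylation of the phenoxide; K2CO3 in acetone does not enolise the aryl ketone appreciably, so only oxygen should be alkylated.

Step 3
Reactants: 3 1-(3-bromo-4,5-dimethoxyphenyl)ethan-1-one; 4 3-(4-hydroxyphenyl)propan-1-ol
Product: 5 1-{3-[4-(3-hydroxypropyl)phenoxy]-4,5-dimethoxyphenyl}ethan-1-one
Conditions: CuI (10 mol %), picolinic acid (20 mol %), K3PO4, DMSO, 90 °C
Reagents that add atoms: none
Why: Ligand-accelerated Ullmann diaryl ether synthesis; the picolinic acid system is suited to ortho-substituted aryl bromides, the phenoxide should couple far faster than the aliphatic hydroxyl, and the meta-acetyl group mildly activates the bromide.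

Step 4
Reactants: 5 1-{3-[4-(3-hydroxypropyl)phenoxy]-4,5-dimethoxyphenyl}ethan-1-one
Product: 6 3-[4-(5-acetyl-2,3-dimethoxyphenoxy)phenyl]propanal
Conditions: Dess–Martin periodinane, CH2Cl2, 0 °C to rt
Reagents that add atoms: none
Why: Dess–Martin oxidation of a primary alcohol stops at the aldehyde under near-neutral conditions that leave the diaryl ether, the methyl ethers and the aryl ketone untouched.

Step 5
Reactants: 7 3-bromophenol; 8 dimethyl (1-diazo-2-oxopropyl)phosphonate
Product: 9 dimethyl [1-(3-bromophenoxy)-2-oxopropyl]phosphonate (racemic)
Conditions: Rh2(OAc)4 (2 mol %), toluene, 90 °C, slow addition of 8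
Reagents that add atoms: none
Why: Rhodium-carbenoid O–H insertion; the electrophilic carbenoid from the α-diazo-β-ketophosphonate should be captured by the unhindered phenol faster than it rearranges, so the future ring C–O–ring D bond forms before any ortho substituent exists; the new stereocentre is racemic and is erased in step 6.

Step 6
Reactants: 9 dimethyl [1-(3-bromophenoxy)-2-oxopropyl]phosphonate; 6 3-[4-(5-acetyl-2,3-dimethoxyphenoxy)phenyl]propanal
Product: 10 (3Z)-6-[4-(5-acetyl-2,3-dimethoxyphenoxy)phenyl]-3-(3-bromophenoxy)hex-3-en-2-one
Conditions: NaH, THF, 0 °C; then 6, 0 °C to rt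
Reagents that add atoms: none
Why: Horner–Wadsworth–Emmons olefination; the phosphonate, acidified by both the ketone and the aryloxy group, is deprotonated selectively and should react with the aldehyde and not the aryl ketone of 6, and reversible addition should funnel to the isomer with acyl and alkyl trans, which is the Z enol ether the diene needs.

Step 7
Reactants: 10 (3Z)-6-[4-(5-acetyl-2,3-dimethoxyphenoxy)phenyl]-3-(3-bromophenoxy)hex-3-en-2-one
Product: 11 (3Z)-3-(3-bromophenoxy)-2-(tert-butyldimethylsiloxy)-6-(4-{5-[1-(tert-butyldimethylsiloxy)ethenyl]-2,3-dimethoxyphenoxy}phenyl)hexa-1,3-diene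
Conditions: TBSOTf (2.5 equiv), Et3N, CH2Cl2, −78 to 0 °C
Reagents that add atoms: tert-butyldimethylsilyl trifluoromethanesulfonate, CC(C)(C)[Si](C)(C)OS(=O)(=O)C(F)(F)F
Why: Soft enolisation with silyl triflate and amine base; kinetic deprotonation of the enone should occur at the α′-methyl group to give the cross-conjugated 2-siloxydiene, and the aryl methyl ketone is silylated on purpose so that it is masked during the cycloaddition and released by the same fluoride treatment.

Step 8
Reactants: 11 (3Z)-3-(3-bromophenoxy)-2-(tert-butyldimethylsiloxy)-6-(4-{5-[1-(tert-butyldimethylsiloxy)ethenyl]-2,3-dimethoxyphenoxy}phenyl)hexa-1,3-diene; 12 ethynyl p-tolyl sulfone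
Product: 15 1-{3-[4-(2-{2-(3-bromophenoxy)-3-hydroxyphenyl}ethyl)phenoxy]-4,5-dimethoxyphenyl}ethan-1-one, via cyclohexa-1,4-diene sulfone cycloadduct 13 (not isolated), via bis-silylated aryl ether 14 (not isolated)
Conditions: 12 (1.1 equiv), toluene, 90 °C; then DBU (2 equiv), rt; then TBAF, THF, 0 °C to rt
Reagents that add atoms: none
Why: The electron-rich diene 11, whose Z enol ether geometry keeps the alkyl chain outside the s-cis conformation, and the electron-poor alkyne 12 should combine in a normal-electron-demand intermolecular [4+2] cycloaddition that forms the C3–C4 and C5–C6 bonds of ring D in one suprafacial step and so closes the six-membered carbocycle as cyclohexa-1,4-diene 13. DBU then removes a doubly allylic ring CH2 proton, the anion is reprotonated at the carbon bearing sulfur, and 1,2-elimination of p-toluenesulfinate from the resulting allylic sulfone aromatises the ring to silyl ether 14; TBAF finally cleaves the aryl silyl ether to the phenol and the spectator enol silane back to the acetophenone. The closest known reaction type is the Diels–Alder reaction of 2-siloxybuta-1,3-dienes with alkynyl sulfones used as acetylene equivalents, followed by loss of sulfinate. The only stereocentre formed (the alkyl-bearing carbon of 13) is racemic and disappears on aromatisation, so no stereocontrol is needed. Regioselectivity is not needed either, because the carbon that carried sulfur ends as C–H whichever way the alkyne adds. What is needed is chemoselectivity for the conjugated diene over the isolated aryl enol silane, secured because only the diene can react by a concerted cycloaddition at this temperature. Also needed is removal of unreacted 12 before phenoxide is released, which the amine stage provides by adding to it.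

Step 9
Reactants: 15 1-{3-[4-(2-{2-(3-bromophenoxy)-3-hydroxyphenyl}ethyl)phenoxy]-4,5-dimethoxyphenyl}ethan-1-one
Product: 16 1-{3-[4-(2-{2-(3-bromophenoxy)-3-methoxyphenyl}ethyl)phenoxy]-4,5-dimethoxyphenyl}ethan-1-one
Conditions: MeI, K2CO3, acetone, reflux
Reagents that add atoms: iodomethane, CI
Why: Williamson O-methylation of the ring D phenol, so that the methyl ketone is the only acidic site in the ring closure; the weak base should not C-alkylate the ketone.

Step 10
Reactants: 16 1-{3-[4-(2-{2-(3-bromophenoxy)-3-methoxyphenyl}ethyl)phenoxy]-4,5-dimethoxyphenyl}ethan-1-one
Product: 17 marchantin G tri-O-methyl ether (18-membered ketone with methyl ethers on the ring D oxygen and both free ring B oxygens)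
Conditions: Pd(OAc)2 (10 mol %), XPhos (20 mol %), NaOtBu (2.5 equiv), toluene, 80 °C, syringe-pump addition of 16 (final 2 mM)
Reagents that add atoms: none
Why: Palladium-catalysed ketone α-arylation run intramolecularly at high dilution: zerovalent palladium, formed in situ from Pd(OAc)2 and the bulky biarylphosphine, inserts into the ring C–Br bond, the tethered sodium enolate displaces bromide on palladium, and C–C reductive elimination closes the unstrained 18-membered ring. Full enolate formation with NaOtBu should suppress aldol chemistry, and at this dilution a second, intermolecular arylation of the product enolate should be slow.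

Step 11
Reactants: 17 marchantin G tri-O-methyl ether
Product: 18 marchantin G
Conditions: BBr3, CH2Cl2, −78 to 0 °C; then H2O, work-up under argon
Reagents that add atoms: none
Why: Lewis-acid cleavage of aryl methyl ethers with BBr3; the three methyl ethers are cleaved through bromoborane–oxonium intermediates while diaryl ethers and the ketone are not attacked, and hydrolysis of the aryl borates releases the catechol and the ring D phenol.

## Compound list

1 | 1-(4-hydroxy-3-methoxyphenyl)ethan-1-one (acetovanillone) | CC(=O)c1ccc(O)c(OC)c1 | starting material
2 | 1-(3-bromo-4-hydroxy-5-methoxyphenyl)ethan-1-one | CC(=O)c1cc(Br)c(O)c(OC)c1 | intermediate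
3 | 1-(3-bromo-4,5-dimethoxyphenyl)ethan-1-one | CC(=O)c1cc(Br)c(OC)c(OC)c1 | intermediate
4 | 3-(4-hydroxyphenyl)propan-1-ol | OCCCc1ccc(O)cc1 | starting material
5 | 1-{3-[4-(3-hydroxypropyl)phenoxy]-4,5-dimethoxyphenyl}ethan-1-one | CC(=O)c1cc(Oc2ccc(CCCO)cc2)c(OC)c(OC)c1 | intermediate
6 | 3-[4-(5-acetyl-2,3-dimethoxyphenoxy)phenyl]propanal | CC(=O)c1cc(Oc2ccc(CCC=O)cc2)c(OC)c(OC)c1 | intermediate
7 | 3-bromophenol | Oc1cccc(Br)c1 | starting material
8 | dimethyl (1-diazo-2-oxopropyl)phosphonate | COP(=O)(OC)C(=[N+]=[N-])C(C)=O | starting material
9 | dimethyl [1-(3-bromophenoxy)-2-oxopropyl]phosphonate (racemic) | COP(=O)(OC)C(Oc1cccc(Br)c1)C(C)=O | intermediate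
10 | (3Z)-6-[4-(5-acetyl-2,3-dimethoxyphenoxy)phenyl]-3-(3-bromophenoxy)hex-3-en-2-one | CC(=O)/C(Oc1cccc(Br)c1)=C/CCc1ccc(Oc2cc(cc(OC)c2OC)C(C)=O)cc1 | intermediate
11 | (3Z)-3-(3-bromophenoxy)-2-(tert-butyldimethylsiloxy)-6-(4-{5-[1-(tert-butyldimethylsiloxy)ethenyl]-2,3-dimethoxyphenoxy}phenyl)hexa-1,3-diene | C=C(O[Si](C)(C)C(C)(C)C)/C(Oc1cccc(Br)c1)=C/CCc1ccc(Oc2cc(cc(OC)c2OC)C(=C)O[Si](C)(C)C(C)(C)C)cc1 | intermediate
12 | ethynyl p-tolyl sulfone | Cc1ccc(cc1)S(=O)(=O)C#C | starting material
13 | 2-(3-bromophenoxy)-1-(tert-butyldimethylsiloxy)-3-[2-(4-{5-[1-(tert-butyldimethylsiloxy)ethenyl]-2,3-dimethoxyphenoxy}phenyl)ethyl]-4-(4-methylbenzenesulfonyl)cyclohexa-1,4-diene (racemic, not isolated) | CC(C)(C)[Si](C)(C)OC1=C(Oc2cccc(Br)c2)C(CCc2ccc(Oc3cc(cc(OC)c3OC)C(=C)O[Si](C)(C)C(C)(C)C)cc2)C(=CC1)S(=O)(=O)c1ccc(C)cc1 | intermediate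
14 | tert-butyl silyl ether of 15 that also carries the ring B enol silane: [2-(3-bromophenoxy)-3-(2-arylethyl)phenoxy](tert-butyl)dimethylsilane (not isolated) | CC(C)(C)[Si](C)(C)Oc1cccc(CCc2ccc(Oc3cc(cc(OC)c3OC)C(=C)O[Si](C)(C)C(C)(C)C)cc2)c1Oc1cccc(Br)c1 | intermediate
15 | 1-{3-[4-(2-{2-(3-bromophenoxy)-3-hydroxyphenyl}ethyl)phenoxy]-4,5-dimethoxyphenyl}ethan-1-one | CC(=O)c1cc(Oc2ccc(CCc3cccc(O)c3Oc3cccc(Br)c3)cc2)c(OC)c(OC)c1 | intermediate
16 | 1-{3-[4-(2-{2-(3-bromophenoxy)-3-methoxyphenyl}ethyl)phenoxy]-4,5-dimethoxyphenyl}ethan-1-one | CC(=O)c1cc(Oc2ccc(CCc3cccc(OC)c3Oc3cccc(Br)c3)cc2)c(OC)c(OC)c1 | intermediate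
17 | marchantin G tri-O-methyl ether | O=C1Cc2cccc(c2)Oc2c(OC)cccc2CCc2ccc(cc2)Oc2cc1cc(OC)c2OC | intermediate
18 | marchantin G | O=C1Cc2cccc(c2)Oc2c(O)cccc2CCc2ccc(cc2)Oc2cc1cc(O)c2O | target

## Step count and least certain steps

Total: 11 steps. Longest linear sequence: 10 steps (1 to 18 through steps 1–4 and 6–11); step 5 lies on the one-step side branch.

**Key step (step 8).** The most likely failures are:
- hydrolysis of the dienol silane before a slow cycloaddition is complete;
- incomplete migration of the vinyl sulfone into the allylic position, so that non-aromatised sulfones remain;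
- conjugate addition of the phenoxide, once freed, to alkynyl sulfone that has not been consumed.

The fallback sets out from 11 and returns to the route at 15. The diene would be combined with (E)-1,2-bis(phenylsulfonyl)ethene, an alkene-level acetylene equivalent and a stronger dienophile that should react at lower temperature. This should give the isolable racemic trans-4,5-bis(phenylsulfonyl)cyclohexene adduct F1. Excess DBU would then expel benzenesulfinic acid twice: first to the vinyl sulfone, then, after the same allylic shift as in the main route, to the arene. This gives 14, which yields 15 on fluoride treatment.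

**Step 10.** The most likely failures are intermolecular enolate arylation (oligomers) outrunning ring closure at any practical concentration, a second arylation at the more acidic CH2 of the product, and reductive loss of bromine when the arylpalladium intermediate waits too long for its enolate. The reaction type is established for small rings, but the ring size is untested. The fallback moves the ring closure to the ring A–O–ring B ether. It is a restart: it sets out from 8 and 12 and returns at 17.
- (3-Hydroxyphenyl)acetic acid would be converted into its trianion with LiN(SiMe3)2 and acylated with methyl 3-bromo-4,5-dimethoxybenzoate; acidic work-up with decarboxylation should give 1-(3-bromo-4,5-dimethoxyphenyl)-2-(3-hydroxyphenyl)ethan-1-one F2.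
- O–H insertion of 8 (Rh2(OAc)4) would give the aryloxy ketophosphonate F3.
- Olefination with purchased 3-[4-(benzyloxy)phenyl]propanal would give the Z enone F4; the ketophosphonate is expected to be clearly more acidic than the diarylethanone CH2.
- Double silylation would give the bis-enol silane diene F5, and cycloaddition with 12 followed by DBU and TBAF the bromo keto phenol F6.
- O-Methylation would give the methyl ether F7; debenzylation with BCl3 and pentamethylbenzene, which spares the aryl bromide, the ring A phenol F8.
- A high-dilution Ullmann ring closure (CuI, N,N-dimethylglycine, Cs2CO3, dioxane, 100 °C, oxygen excluded) between the ring A phenol and the ring B bromide would deliver 17.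

**Step 6.** The most likely failures are incomplete geometric control (the E enol ether cannot reach a reactive s-cis diene) and base-induced self-condensation of aldehyde 6. The fallback sets out from 6 and 7 and returns at 10. Wittig reaction of 6 with (acetylmethylene)triphenylphosphorane would give the (E)-enone F9. Nucleophilic epoxidation (H2O2, NaOH, MeOH) would give the racemic trans-epoxy ketone F10. Opening of F10 at the carbon α to the ketone by the phenoxide of 7 (Cs2CO3, DMF), followed by dehydration of the β-hydroxy ketone under the same conditions, should give 10 as the thermodynamically preferred Z isomer.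

**Step 3.** The most likely failures are slow coupling at the bromide flanked by a methoxy group, allowing base-induced condensation of the methyl ketone and some arylation of the primary alcohol. The fallback sets out from 3 and returns at 5. Miyaura borylation (PdCl2(dppf), KOAc, bis(pinacolato)diboron, dioxane, 90 °C) would give the pinacol boronate F11. Chan–Lam coupling of F11 with 4 (Cu(OAc)2, pyridine, molecular sieves, air, CH2Cl2, rt) forms the same ether oxidatively at room temperature, where the phenol reacts and the aliphatic alcohol does not.

## Further compounds

F1 | step 8 | 2-(3-bromophenoxy)-1-(tert-butyldimethylsiloxy)-3-[2-(4-{5-[1-(tert-butyldimethylsiloxy)ethenyl]-2,3-dimethoxyphenoxy}phenyl)ethyl]-4,5-bis(phenylsulfonyl)cyclohex-1-ene (racemic, sulfonyl groups trans, mixture at C3) | O=S(=O)(c1ccccc1)[C@H]1C(CCc2ccc(Oc3cc(cc(OC)c3OC)C(=C)O[Si](C)(C)C(C)(C)C)cc2)C(Oc2cccc(Br)c2)=C(O[Si](C)(C)C(C)(C)C)C[C@@H]1S(=O)(=O)c1ccccc1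
F2 | step 10 | 1-(3-bromo-4,5-dimethoxyphenyl)-2-(3-hydroxyphenyl)ethan-1-one | COc1cc(cc(Br)c1OC)C(=O)Cc1cccc(O)c1
F3 | step 10 | dimethyl (1-{3-[2-(3-bromo-4,5-dimethoxyphenyl)-2-oxoethyl]phenoxy}-2-oxopropyl)phosphonate (racemic) | COP(=O)(OC)C(Oc1cccc(CC(=O)c2cc(Br)c(OC)c(OC)c2)c1)C(C)=O
F4 | step 10 | (3Z)-6-[4-(benzyloxy)phenyl]-3-{3-[2-(3-bromo-4,5-dimethoxyphenyl)-2-oxoethyl]phenoxy}hex-3-en-2-one | CC(=O)/C(Oc1cccc(CC(=O)c2cc(Br)c(OC)c(OC)c2)c1)=C/CCc1ccc(OCc2ccccc2)cc1
F5 | step 10 | (3Z)-6-[4-(benzyloxy)phenyl]-3-{3-[2-(3-bromo-4,5-dimethoxyphenyl)-2-(tert-butyldimethylsiloxy)ethenyl]phenoxy}-2-(tert-butyldimethylsiloxy)hexa-1,3-diene (geometry of the styryl enol silane not defined) | C=C(O[Si](C)(C)C(C)(C)C)/C(Oc1cccc(C=C(O[Si](C)(C)C(C)(C)C)c2cc(Br)c(OC)c(OC)c2)c1)=C/CCc1ccc(OCc2ccccc2)cc1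
F6 | step 10 | 2-[3-(2-{2-[4-(benzyloxy)phenyl]ethyl}-6-hydroxyphenoxy)phenyl]-1-(3-bromo-4,5-dimethoxyphenyl)ethan-1-one | COc1cc(cc(Br)c1OC)C(=O)Cc1cccc(Oc2c(O)cccc2CCc2ccc(OCc3ccccc3)cc2)c1
F7 | step 10 | 2-[3-(2-{2-[4-(benzyloxy)phenyl]ethyl}-6-methoxyphenoxy)phenyl]-1-(3-bromo-4,5-dimethoxyphenyl)ethan-1-one | COc1cc(cc(Br)c1OC)C(=O)Cc1cccc(Oc2c(OC)cccc2CCc2ccc(OCc3ccccc3)cc2)c1
F8 | step 10 | 1-(3-bromo-4,5-dimethoxyphenyl)-2-[3-(2-{2-(4-hydroxyphenyl)ethyl}-6-methoxyphenoxy)phenyl]ethan-1-one | COc1cc(cc(Br)c1OC)C(=O)Cc1cccc(Oc2c(OC)cccc2CCc2ccc(O)cc2)c1
F9 | step 6 | (3E)-6-[4-(5-acetyl-2,3-dimethoxyphenoxy)phenyl]hex-3-en-2-one | CC(=O)/C=C/CCc1ccc(Oc2cc(cc(OC)c2OC)C(C)=O)cc1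
F10 | step 6 | trans-3,4-epoxy-6-[4-(5-acetyl-2,3-dimethoxyphenoxy)phenyl]hexan-2-one (racemic, one enantiomer drawn) | CC(=O)[C@H]1O[C@@H]1CCc1ccc(Oc2cc(cc(OC)c2OC)C(C)=O)cc1
F11 | step 3 | 1-[3,4-dimethoxy-5-(4,4,5,5-tetramethyl-1,3,2-dioxaborolan-2-yl)phenyl]ethan-1-one | CC(=O)c1cc(B2OC(C)(C)C(C)(C)O2)c(OC)c(OC)c1
A1 | alternative 1 | 2-[2-(4-{5-[2-(3-fluoro-4-nitrobenzyl)-1,3-dioxolan-2-yl]-2,3-dimethoxyphenoxy}phenyl)ethyl]-6-methoxyphenol | COc1cc(cc(Oc2ccc(CCc3cccc(OC)c3O)cc2)c1OC)C1(Cc2ccc([N+](=O)[O-])c(F)c2)OCCO1
A2 | alternative 1 | nitro-substituted macrocyclic ketal, tri-O-methyl | COc1cc2cc(c1OC)Oc1ccc(cc1)CCc1cccc(OC)c1Oc1cc(ccc1[N+](=O)[O-])CC21OCCO1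
A3 | alternative 2 | 18-membered arylacetate macrolactone on the central ring B oxygen, di-O-methyl | O=C1Cc2cccc(c2)Oc2c(OC)cccc2CCc2ccc(cc2)Oc2cccc(OC)c2O1
A4 | alternative 2 | di-O-methyl marchantin G with free central hydroxyl on ring B | O=C1Cc2cccc(c2)Oc2c(OC)cccc2CCc2ccc(cc2)Oc2cc1cc(OC)c2O
A5 | alternative 3 | 3-methoxybenzyne | COC1=CC=CC#C1
A6 | alternative 3 | 2-[2-(4-benzyloxyphenyl)ethyl]-6-methoxyphenol | COc1cccc(CCc2ccc(OCc3ccccc3)cc2)c1O
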